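**Strategy.** The target is cut at C1–C8 (numbering used throughout: C1 allyl-bearing bridgehead, C2=C3(OMe), C4–OH, C5, C6 aryl, C7 methyl, C8 bridging carbonyl). This turns the bicyclo[3.2.1]octenone into a plain cyclopentanone, ring C1–C8–C5–C6–C7, whose α-quaternary ketone is a latent β-keto ester. The key step makes this ring from an acyclic thioenoate ester: copper-catalysed asymmetric methyl addition creates C7 and generates the C1 enolate, which closes onto the C8 ester (Dieckmann). All other centres are relayed from C7: decarboxylative allylation (C1), conjugate arylation (C6), a second, bridging Claisen closure C4–C5, then dehydrogenation and carbonyl reduction.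

Key step: step 2

Assumption: ylide 2 and acrylate 9 are counted as purchasable (each is otherwise one known step from bulk chemicals), and the Tol-BINAP antipode in step 2 is the one that gives the 3S adduct.

Step 1
Reactants: 1 methyl 4-oxobutanoate; 2 S-ethyl (triphenylphosphoranylidene)thioacetate
Product: 3 methyl (4E)-6-(ethylsulfanyl)-6-oxohex-4-enoate
Conditions: CH2Cl2, 20 °C
Reagents that add atoms: S-ethyl (triphenylphosphoranylidene)thioacetate, CCSC(=O)C=P(c1ccccc1)(c1ccccc1)c1ccccc1
Why: Wittig olefination with a carbonyl-stabilised ylide should convert the aldehyde (not the ester) into the (E)-α,β-unsaturated thioester.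

Step 2
Reactants: 3 methyl (4E)-6-(ethylsulfanyl)-6-oxohex-4-enoate; 4 methylmagnesium bromide
Product: 6 S-ethyl (1R,2S)-2-methyl-5-oxocyclopentane-1-carbothioate, via bromomagnesium thioester enolate 5 (not isolated)
Conditions: CuI (1 mol%), (S)-Tol-BINAP (1.2 mol%), MeMgBr (1.2 equiv), t-BuOMe, −70 °C; then warm to 20 °C; aq. NH4Cl
Reagents that add atoms: methylmagnesium bromide, C[Mg]Br
Why: A chiral monovalent copper–bisphosphine methyl species adds to the β-carbon of the thioenoate (enantioselective conjugate addition), which creates the methyl-bearing centre C7 and generates the magnesium thioester enolate only at the future C1. On warming, this enolate attacks the remote methyl ester (future C8) and expels methoxide, a Dieckmann-type Claisen condensation that forms the C1–C8 bond; the closest known reaction type is the tandem conjugate addition–Dieckmann cyclisation of enoate esters. The cyclopentanone closes in a 5-exo-trig mode, the enolate carbon attacking an exocyclic ester carbonyl. C7 is set by the ligand antipode, whereas C1 is epimerisable and should settle trans to the methyl group. The step needs regioselective enolate formation and 1,4- over 1,2-selectivity of the Grignard reagent: the first is secured because the enolate is formed by the addition itself at the more acidic thioester α-position, the second by the low temperature and the high reactivity of thioenoates under copper catalysis, and deprotonation of the β-keto thioester by the released methoxide drives the closure.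

Step 3
Reactants: 6 S-ethyl (1R,2S)-2-methyl-5-oxocyclopentane-1-carbothioate; 7 prop-2-en-1-ol
Product: 8 prop-2-en-1-yl (1R,2S)-2-methyl-5-oxocyclopentane-1-carboxylate
Conditions: AgOCOCF3 (1.1 equiv), prop-2-en-1-ol (5 equiv), THF, 20 °C
Reagents that add atoms: prop-2-en-1-ol, C=CCO
Why: Thiophilic silver activation makes the β-keto thioester an acylating agent (acyl substitution), so the alcohol should give the allyl β-keto ester without touching the methyl-bearing centre, while the carbon between the carbonyls stays epimerisable and trans.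

Step 4
Reactants: 8 prop-2-en-1-yl (1R,2S)-2-methyl-5-oxocyclopentane-1-carboxylate; 9 methyl 2-methoxyprop-2-enoate
Product: 10 prop-2-en-1-yl (2S)-1-(2,3-dimethoxy-3-oxopropyl)-2-methyl-5-oxocyclopentane-1-carboxylate
Conditions: Cs2CO3 (0.3 equiv), MeCN, 40 °C
Reagents that add atoms: methyl 2-methoxyprop-2-enoate, C=C(OC)C(=O)OC
Why: Michael addition of the β-keto ester enolate to the 2-methoxyacrylate should attach the future C2–C4 chain at the doubly activated carbon; the configurations of the new quaternary carbon and of the methoxy-bearing carbon do not matter, because the first is planarised in step 5 and the second in step 8.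

Step 5
Reactants: 10 prop-2-en-1-yl (2S)-1-(2,3-dimethoxy-3-oxopropyl)-2-methyl-5-oxocyclopentane-1-carboxylate
Product: 11 methyl 2-methoxy-3-[(1S,2S)-2-methyl-5-oxo-1-(prop-2-en-1-yl)cyclopentyl]propanoate
Conditions: Pd(PPh3)4 (5 mol%), THF, 20 °C
Reagents that add atoms: none
Why: Tsuji decarboxylative allylation: zerovalent palladium ionises the allyl ester, loss of CO2 gives the enolate only at the substituted α-carbon, and the allyl fragment should recombine on the face anti to the vicinal methyl group, which sets the quaternary centre C1.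

Step 6
Reactants: 11 methyl 2-methoxy-3-[(1S,2S)-2-methyl-5-oxo-1-(prop-2-en-1-yl)cyclopentyl]propanoate
Product: 13 methyl 2-methoxy-3-[(1S,5S)-5-methyl-2-oxo-1-(prop-2-en-1-yl)cyclopent-3-en-1-yl]propanoate, via trimethylsilyl enol ether 12 (not isolated)
Conditions: Me3SiOTf, Et3N, CH2Cl2, 0 °C; then Pd(OAc)2 (1.1 equiv), MeCN, 20 °C
Reagents that add atoms: none
Why: Saegusa–Ito oxidation: the ketone has α-hydrogens on one side only, so soft enolisation gives a single silyl enol ether, which divalent palladium should dehydrogenate to the enone without affecting the ester or the stereocentres.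

Step 7
Reactants: 13 methyl 2-methoxy-3-[(1S,5S)-5-methyl-2-oxo-1-(prop-2-en-1-yl)cyclopent-3-en-1-yl]propanoate; 14 (3,4-dimethoxyphenyl)boronic acid
Product: 15 methyl 3-[(1S,2S,3R)-3-(3,4-dimethoxyphenyl)-2-methyl-5-oxo-1-(prop-2-en-1-yl)cyclopentyl]-2-methoxypropanoate
Conditions: [Rh(OH)(cod)]2 (2.5 mol%), 14 (2 equiv), 1,4-dioxane/H2O 10:1, 40 °C
Reagents that add atoms: (3,4-dimethoxyphenyl)boronic acid, COc1ccc(B(O)O)cc1OC
Why: Hayashi–Miyaura conjugate arylation: the aryl–rhodium species should add to the enone β-carbon from the face anti to the vicinal methyl group, which sets C6 with aryl trans to methyl.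

Step 8
Reactants: 15 methyl 3-[(1S,2S,3R)-3-(3,4-dimethoxyphenyl)-2-methyl-5-oxo-1-(prop-2-en-1-yl)cyclopentyl]-2-methoxypropanoate
Product: 18 (1R,5R,6S,7S)-6-(3,4-dimethoxyphenyl)-3-methoxy-7-methyl-1-(prop-2-en-1-yl)bicyclo[3.2.1]oct-2-ene-4,8-dione, via lithium enolate 16 (not isolated), via phenylselanyl diketone 17 (not isolated)
Conditions: LiN(SiMe3)2 (2.3 equiv), THF, −78 to −20 °C; PhSeBr (1.5 equiv), −78 °C; then NaIO4, NaHCO3, THF/H2O, 0 to 20 °C
Reagents that add atoms: none
Why: Dieckmann-type intramolecular Claisen acylation: the ketone can enolise only towards C5, and that enolate should attack the side-chain ester on the ring face carrying the chain (anti to the C6 aryl group), which closes the six-membered ring and fixes C5, while the second equivalent of base converts the bridged β-diketone into its only possible enolate (C3–C4) and so shields it from retro-Claisen cleavage; selenenylation of that enolate and selenoxide syn-elimination (the only β-hydrogens are on C2) then install the C2=C3 double bond.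

Step 9
Reactants: 18 (1R,5R,6S,7S)-6-(3,4-dimethoxyphenyl)-3-methoxy-7-methyl-1-(prop-2-en-1-yl)bicyclo[3.2.1]oct-2-ene-4,8-dione
Product: 19 (1R,4R,5S,6S,7S)-6-(3,4-dimethoxyphenyl)-4-hydroxy-3-methoxy-7-methyl-1-(prop-2-en-1-yl)bicyclo[3.2.1]oct-2-en-8-one
Conditions: NaBH4 (1 equiv), CeCl3·7H2O (1.1 equiv), MeOH, −78 °C
Reagents that add atoms: none
Why: Luche reduction: trivalent cerium activation should direct hydride 1,2 to the conjugated C4 carbonyl in preference to the hindered, non-conjugated bridging ketone C8, and attack from the face syn to the C8 bridge (axial, away from the C6–C7 bridge) should give the pseudo-equatorial 4R alcohol.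

**Compound list**

1 | methyl 4-oxobutanoate | COC(=O)CCC=O | starting material
2 | S-ethyl (triphenylphosphoranylidene)thioacetate | CCSC(=O)C=P(c1ccccc1)(c1ccccc1)c1ccccc1 | starting material
3 | methyl (4E)-6-(ethylsulfanyl)-6-oxohex-4-enoate | CCSC(=O)/C=C/CCC(=O)OC | intermediate
4 | methylmagnesium bromide | C[Mg]Br | starting material
5 | bromomagnesium enolate of S-ethyl (3S)-6-methoxy-3-methyl-6-oxohexanethioate | CCSC(O[Mg]Br)=C[C@@H](C)CCC(=O)OC | intermediate
6 | S-ethyl (1R,2S)-2-methyl-5-oxocyclopentane-1-carbothioate | CCSC(=O)[C@H]1C(=O)CC[C@@H]1C | intermediate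
7 | prop-2-en-1-ol | C=CCO | starting material
8 | prop-2-en-1-yl (1R,2S)-2-methyl-5-oxocyclopentane-1-carboxylate | C=CCOC(=O)[C@H]1C(=O)CC[C@@H]1C | intermediate
9 | methyl 2-methoxyprop-2-enoate | C=C(OC)C(=O)OC | starting material
10 | prop-2-en-1-yl (2S)-1-(2,3-dimethoxy-3-oxopropyl)-2-methyl-5-oxocyclopentane-1-carboxylate (mixture at C1 and at the methoxy carbon) | C=CCOC(=O)C1(CC(OC)C(=O)OC)C(=O)CC[C@@H]1C | intermediate
11 | methyl 2-methoxy-3-[(1S,2S)-2-methyl-5-oxo-1-(prop-2-en-1-yl)cyclopentyl]propanoate (epimers at the methoxy carbon) | C=CC[C@@]1(CC(OC)C(=O)OC)C(=O)CC[C@@H]1C | intermediate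
12 | methyl 2-methoxy-3-[(1S,5S)-5-methyl-1-(prop-2-en-1-yl)-2-(trimethylsilyloxy)cyclopent-2-en-1-yl]propanoate | C=CC[C@@]1(CC(OC)C(=O)OC)C(O[Si](C)(C)C)=CC[C@@H]1C | intermediate
13 | methyl 2-methoxy-3-[(1S,5S)-5-methyl-2-oxo-1-(prop-2-en-1-yl)cyclopent-3-en-1-yl]propanoate | C=CC[C@@]1(CC(OC)C(=O)OC)C(=O)C=C[C@@H]1C | intermediate
14 | (3,4-dimethoxyphenyl)boronic acid | COc1ccc(B(O)O)cc1OC | starting material
15 | methyl 3-[(1S,2S,3R)-3-(3,4-dimethoxyphenyl)-2-methyl-5-oxo-1-(prop-2-en-1-yl)cyclopentyl]-2-methoxypropanoate | C=CC[C@@]1(CC(OC)C(=O)OC)C(=O)C[C@@H](c2ccc(OC)c(OC)c2)[C@@H]1C | intermediate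
16 | lithium C3–C4 enolate of the bridged 3-methoxy-4,8-dione (ring configuration as in 18) | C=CC[C@@]12CC(OC)=C(O[Li])[C@@H](C1=O)[C@@H](c1ccc(OC)c(OC)c1)[C@@H]2C | intermediate
17 | 6-(3,4-dimethoxyphenyl)-3-methoxy-7-methyl-3-(phenylselanyl)-1-(prop-2-en-1-yl)bicyclo[3.2.1]octane-4,8-dione (C3 epimers, ring configuration as in 18) | C=CC[C@@]12CC(OC)([Se]c3ccccc3)C(=O)[C@@H](C1=O)[C@@H](c1ccc(OC)c(OC)c1)[C@@H]2C | intermediate
18 | (1R,5R,6S,7S)-6-(3,4-dimethoxyphenyl)-3-methoxy-7-methyl-1-(prop-2-en-1-yl)bicyclo[3.2.1]oct-2-ene-4,8-dione | C=CC[C@@]12C=C(OC)C(=O)[C@@H](C1=O)[C@@H](c1ccc(OC)c(OC)c1)[C@@H]2C | intermediate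
19 | (1R,4R,5S,6S,7S)-6-(3,4-dimethoxyphenyl)-4-hydroxy-3-methoxy-7-methyl-1-(prop-2-en-1-yl)bicyclo[3.2.1]oct-2-en-8-one | C=CC[C@@]12C=C(OC)[C@H](O)[C@@H](C1=O)[C@@H](c1ccc(OC)c(OC)c1)[C@@H]2C | target

**Step count and risks**

Total steps: 9. Longest linear sequence: 9 steps (1 to 19).

Step 2 is the most exposed. Ring closure may lag behind the conjugate addition, so that the magnesium enolate is protonated or condenses intermolecularly, or residual Grignard reagent attacks an ester on warming. The fallback sets out from 3: the copper-catalysed addition is run alone and quenched cold to isolate S-ethyl (3S)-6-methoxy-3-methyl-6-oxohexanethioate F1. The ring is then closed in a separate Dieckmann condensation with NaN(SiMe3)2 in THF at −78 °C, where regiocontrol rests on the higher acidity of the thioester α-methylene instead of on the addition; this returns to 6.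

Step 8 comes next. The liberated methoxide may reopen the strained bridged β-diketone by retro-Claisen cleavage, or the base may enolise the side-chain ester instead of the ketone. The fallback sets out from 15 and replaces the basic Claisen by a soft-enolisation acylation with a non-nucleophilic leaving group. Saponification (LiOH, THF/H2O) gives 3-[(1S,2S,3R)-3-(3,4-dimethoxyphenyl)-2-methyl-5-oxo-1-(prop-2-en-1-yl)cyclopentyl]-2-methoxypropanoic acid F4, which is converted (C6F5OH, carbodiimide) into pentafluorophenyl 3-[(1S,2S,3R)-3-(3,4-dimethoxyphenyl)-2-methyl-5-oxo-1-(prop-2-en-1-yl)cyclopentyl]-2-methoxypropanoate F5. MgBr2·OEt2 and i-Pr2NEt in CH2Cl2 should then effect C-acylation at C5 to (1S,5R,6S,7S)-6-(3,4-dimethoxyphenyl)-3-methoxy-7-methyl-1-(prop-2-en-1-yl)bicyclo[3.2.1]octane-4,8-dione F6. Saegusa–Ito dehydrogenation (Me3SiOTf, Et3N; then Pd(OAc)2) of its only enolisable position returns to 18.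

Step 4 is the third. Conjugate addition to the electron-rich 2-methoxyacrylate at a hindered tertiary carbon may be too slow, and forcing conditions may cleave the β-keto ester. The fallback sets out from 8 and uses the much more electrophilic aldehyde: Et3N-catalysed Michael addition to 2-methoxyprop-2-enal (CH2Cl2, 0 °C) gives prop-2-en-1-yl (2S)-1-(2-methoxy-3-oxopropyl)-2-methyl-5-oxocyclopentane-1-carboxylate F2. Pinnick oxidation (NaClO2, NaH2PO4, 2-methylbut-2-ene) gives 2-methoxy-3-[(2S)-2-methyl-5-oxo-1-(prop-2-en-1-yloxycarbonyl)cyclopentyl]propanoic acid F3, and esterification with (trimethylsilyl)diazomethane in toluene/MeOH returns to 10.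

Further compounds

F1 | step 2 | S-ethyl (3S)-6-methoxy-3-methyl-6-oxohexanethioate | CCSC(=O)C[C@@H](C)CCC(=O)OC
F2 | step 4 | prop-2-en-1-yl (2S)-1-(2-methoxy-3-oxopropyl)-2-methyl-5-oxocyclopentane-1-carboxylate | C=CCOC(=O)C1(CC(OC)C=O)C(=O)CC[C@@H]1C
F3 | step 4 | 2-methoxy-3-[(2S)-2-methyl-5-oxo-1-(prop-2-en-1-yloxycarbonyl)cyclopentyl]propanoic acid | C=CCOC(=O)C1(CC(OC)C(=O)O)C(=O)CC[C@@H]1C
F4 | step 8 | 3-[(1S,2S,3R)-3-(3,4-dimethoxyphenyl)-2-methyl-5-oxo-1-(prop-2-en-1-yl)cyclopentyl]-2-methoxypropanoic acid | C=CC[C@@]1(CC(OC)C(=O)O)C(=O)C[C@@H](c2ccc(OC)c(OC)c2)[C@@H]1C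
F5 | step 8 | pentafluorophenyl 3-[(1S,2S,3R)-3-(3,4-dimethoxyphenyl)-2-methyl-5-oxo-1-(prop-2-en-1-yl)cyclopentyl]-2-methoxypropanoate | C=CC[C@@]1(CC(OC)C(=O)Oc2c(F)c(F)c(F)c(F)c2F)C(=O)C[C@@H](c2ccc(OC)c(OC)c2)[C@@H]1C
F6 | step 8 | (1S,5R,6S,7S)-6-(3,4-dimethoxyphenyl)-3-methoxy-7-methyl-1-(prop-2-en-1-yl)bicyclo[3.2.1]octane-4,8-dione | C=CC[C@@]12CC(OC)C(=O)[C@@H](C1=O)[C@@H](c1ccc(OC)c(OC)c1)[C@@H]2C
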